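Time is the first thing you would turn, so ask what a longer wait can still buy. Here is the flask, with its one run so far:

- south-east: left-handed substrate 0.050 M; right-handed substrate 0.050 M; coupling partner 0.20 M; catalyst 0.10 mM; added ligand 76 µM; the very flask that is asked about, followed so far
- flask: left-handed substrate 0.050 M; coupling partner 0.200 M; catalyst 0.10 mM; added ligand 76 µM; right-handed substrate 0.050 M; time 5.0 min

south-east run (percent of the left-handed substrate and right-handed substrate together charged)

| time / s | left-handed product / % | right-handed product / % |
|---|---|---|
| 10.0 | 14.7 | 9.0 |
| 20.0 | 25.4 | 13.8 |
| 40.0 | 33.1 | 17.5 |
| 60.0 | 36.4 | 20.6 |

(scatter of a reading: 1 percentage point)

- catalyst is single-handed; left-handed substrate and right-handed substrate are mirror images of each other, charged as a racemate, each of them at the stated concentration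
- reactions considered so far: catalyst + added ligand <-> idle complex; 2 coupling partner -> homo dimer; left-handed substrate <-> right-handed substrate; coupling partner -> decomposed reagent; coupling partner + catalyst + left-handed substrate -> catalyst + left-handed product; coupling partner + catalyst + right-handed substrate -> catalyst + right-handed product
- an excess is the difference of the two amounts in percent of their sum
- an excess is below zero if the other one leads

1. left-handed product and right-handed product together, in percent of the left-handed substrate and right-handed substrate charged together, at 5.0 min
2. excess of left-handed product over right-handed product in the product at 5.0 min
3. whether the exchange between left-handed substrate and right-handed substrate keeps pace with the reaction: how far the product's excess at 5.0 min gets from its value without exchange to its value with instant exchange (above 80% keeps pace, below 20% hardly takes part, else lags behind)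

To read time by hand, let x be the logarithm of one over the unreacted share of the two substrates together. Then x reads 0.498 at 20.0 s, 0.705 at 40.0 s and 0.844 at 60.0 s. The later of these two equal steps gains 0.668 of the earlier, so I take the early end as the pace and the late end as a tail shrinking by that ratio. Summing that tail onto the last reading gives 1.12. This end value of x, the reach, is my estimate from scattered readings of what a long wait can deliver, and it means 67.5% product by my reckoning.

Added ligand is the second setting: 76 µM of it stands against 0.10 mM of catalyst, and by hand the reach follows the free catalyst. Coupling partner is the third: by hand the reach follows its charge, 0.200 M here, if its fading pace stays the same.

For the excess, the first reading gives a selectivity factor of 1.75, with the scatter of the readings on it. Without exchange, left over right would form at a ratio of 0.812 by the last reading, yet the last gains give 1.06, larger, though scatter weighs heavily on so small a gain. So I expect the exchange to lag behind, with the excess near its last reading, 27.7%.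

The forecast gives 66% (60% to 78%) and an excess of 22% (16% to 28%), and it parts from me on the exchange, with hardly takes part: “Exchange therefore hardly takes part.”

The flask gives 62.6% with an excess of 26.5%, and the exchange lags behind, getting 62% of the way.

    catalyst + added ligand ⇌ idle complex, settled at all times (K = 8800 /M)
    2 coupling partner → homo dimer (k = 0.0199 /M/s)
    left-handed substrate ⇌ right-handed substrate (k = 0.0338 /s)
    coupling partner → decomposed reagent (k = 0.0228 /s)
    coupling partner + catalyst + left-handed substrate → catalyst + left-handed product (k = 3570 /M²/s)
    coupling partner + catalyst + right-handed substrate → catalyst + right-handed product (k = 1870 /M²/s)

At 5.00 min in this flask the coupling partner, first to run out, stands at 0.00775% of its charge, and ten times as long leaves the part reacted unchanged. Scaled by charge, the reach of 1.12 becomes 0.448 for the neighbour with 0.080 M of coupling partner, which means 36.1%; that flask gives 31.6%.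

Readings and results come from a simulation on assumed constants, noise included.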